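**Retrosynthetic overview**

- The target is the 7-acetate of a labda-12E,14-diene-6β,7β,8α-triol. The acetate goes on last (equatorial 7β-OH). The diene comes from a C9 allyl group (cross-metathesis with methacrolein, then methylenation). Ring B is oxidised from a C7 ketone: 8α-OH by Rubottom oxidation, the cis-6β,7β-diol by α-face hydride reduction of a 6,7-dione.
- The C7 ketone and the C9 side-chain carbon come from a C9 ketone by allyl addition and oxidative 1,3-transposition, then dissolving-metal reduction (9α-H).
- Key disconnection: ring A is opened at C3–C4 and C1–C10. This leaves 6-methylcarvone (ring B with C5 and the C4 isopropenyl group) and a C1–C2–C3 unit, 2,3-bis(phenylsulfonyl)prop-1-ene. Both bonds are made in one flask as a [3+3] annulation: enolate allylation at C10, then hydrogen-atom-transfer radical closure at C4.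
- Enabling feature: in ring A the quaternary carbons C4 (gem-dimethyl) and C10 (angular methyl) flank C5–H and are bridged only by the three CH2 groups C1–C3. C10 is α to C9 of ring B, which can be a ketone. C4 with C18/C19 is a masked isopropenyl group that gives a tertiary radical on H-atom addition.
- Ring order: ring B is bought as (R)-carvone (source of the C5 configuration); ring A is formed in step 2.

Key step: step 2

Remark: bicyclic compounds are named on the labdane skeleton with labdane numbering (ring A C1–C5 and C10, ring B C5–C10, C17 on C8, C18/C19 on C4, C20 on C10; 5α-H and 10β-CH3 throughout), and 2,3-bis(phenylsulfonyl)prop-1-ene is taken as a purchasable reagent.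

Step 1
Reactants: 1 (R)-(−)-carvone
Product: 2 6-methylcarvone (C6 epimer mixture)
Conditions: LiN(iPr)2, THF, −78 °C; MeI, −78 → 0 °C
Reagents that add atoms: iodomethane, CI
Why: Kinetic α′-deprotonation of the cross-conjugated enone and C-methylation of the lithium enolate (enolate alkylation) is standard for carvone; the new centre (later C10) forms as an epimer mixture, which does not matter because it is planarised again in step 2.

Step 2
Reactants: 2 6-methylcarvone (C6 epimer mixture); 3 2,3-bis(phenylsulfonyl)prop-1-ene
Product: 5 2ξ-(phenylsulfonyl)-11,12,13,14,15,16-hexanorlabd-7-en-9-one (C2 epimers), via allylated ketone 4 (not isolated)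
Conditions: LiN(iPr)2, THF, −78 °C; 3 (1.05 equiv), −78 → 0 °C; then in the same flask EtOH, Fe(acac)3 (30 mol %), PhSiH3, 60 °C
Reagents that add atoms: 3 2,3-bis(phenylsulfonyl)prop-1-ene, C=C(CS(=O)(=O)c1ccccc1)S(=O)(=O)c1ccccc1
Why: The lithium enolate of 2 (both C10 epimers give the same planar enolate) adds to the CH2 terminus of 3 and expels benzenesulfinate (addition–elimination, a formal SN2′ enolate allylation), which forms C1–C10 and gives 4; hydrogen-atom transfer from the iron hydride to the CH2 of the isopropenyl group then creates the tertiary C4 radical, which adds to the terminal carbon C3 of the vinyl sulfone and is reduced and protonated at C2, which forms C3–C4 and makes C18 the second geminal methyl. The closest known reactions are the alkylation of 6-substituted carvone enolates with allylic electrophiles and the iron-catalysed reductive coupling of 1,1-disubstituted alkenes with vinyl sulfones (hydrogen-atom-transfer Giese reaction), run here back to back as a [3+3] annulation. Ring A is closed by a 6-endo-trig radical cyclisation after an intermolecular first bond. C10 is set in the ionic stage, where the electrophile enters the enolate face anti to the C5 isopropenyl group (C1 α, methyl β), so the C5 centre of carvone controls it and the epimer mixture 2 converges; C5 is untouched, and the sulfonyl-bearing C2 is formed as a mixture that is erased in step 5. The step needs the order C1–C10 before C3–C4, because closure onto a trigonal C10 from a tether on C5 could only give the cis ring fusion, and this order is secured by finishing the enolate stage cold before silane and iron are added; the trans fusion then follows from the trans-diequatorial C1 and C4 arms. It also needs 6-endo over 5-exo closure, secured by the sulfonyl group on C2 (attack at the unsubstituted, polarity-matched terminus gives a stabilised α-sulfonyl radical), and hydrogen-atom transfer to the electron-rich isopropenyl group in preference to the enone and the vinyl sulfone, which is the normal preference of these iron hydrides.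

Step 3
Reactants: 5 2ξ-(phenylsulfonyl)-11,12,13,14,15,16-hexanorlabd-7-en-9-one (C2 epimers); 6 allylmagnesium bromide
Product: 7 2ξ-(phenylsulfonyl)-14,15,16-trinorlabda-7,12-dien-9-ol (9β-OH expected)
Conditions: CH2=CHCH2MgBr, THF, −78 °C; then H2O
Reagents that add atoms: 6 allylmagnesium bromide, C=CC[Mg]Br
Why: Fast 1,2-addition of the allyl Grignard reagent to the hindered enone carbonyl (Grignard addition, α-face attack anti to the axial C10 methyl expected) should outrun deprotonation of the weakly acidic α-sulfonyl C–H at low temperature, and the new C9 carbinol centre is erased in step 4.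

Step 4
Reactants: 7 2ξ-(phenylsulfonyl)-14,15,16-trinorlabda-7,12-dien-9-ol (9β-OH expected)
Product: 8 2ξ-(phenylsulfonyl)-14,15,16-trinorlabda-8,12-dien-7-one
Conditions: pyridinium chlorochromate (C5H5NH)[CrO3Cl], 4 Å MS, CH2Cl2, rt
Reagents that add atoms: pyridinium chlorochromate, [O-][Cr](=O)(=O)Cl.c1cc[nH+]cc1
Why: Dauben–Babler oxidative 1,3-transposition: the tertiary allylic chromate ester shifts to C7 by a [3,3] process and is oxidised to the Δ8-en-7-one, which puts the carbonyl oxygen (delivered from the chromate) on C7 and the allyl group on the alkene carbon C9 without forming a stereocentre.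

Step 5
Reactants: 8 2ξ-(phenylsulfonyl)-14,15,16-trinorlabda-8,12-dien-7-one
Product: 10 7-(trimethylsilyloxy)-14,15,16-trinorlabda-7,12-diene, via lithium enolate 9 (not isolated)
Conditions: Li, NH3/THF, −78 °C; isoprene; NH3 evaporated; then Me3SiCl, Et3N, THF, −78 → 0 °C
Reagents that add atoms: chlorotrimethylsilane, C[Si](C)(C)Cl
Why: Dissolving-metal (Birch-type) reduction of the tetrasubstituted enone gives the C7 enolate regiospecifically after axial protonation of C9 from the α face (allyl group equatorial, 9α-H), the same reagent cleaves the C2–S bond (reductive desulfonylation), the isolated terminal alkene survives, and O-silylation traps the enolate.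

Step 6
Reactants: 10 7-(trimethylsilyloxy)-14,15,16-trinorlabda-7,12-diene
Product: 12 8α-hydroxy-14,15,16-trinorlabd-12-en-7-one, via silyloxy ketone 11 (not isolated)
Conditions: mCPBA, NaHCO3, CH2Cl2, −20 °C; then HF·pyridine, THF, 0 °C
Reagents that add atoms: 3-chloroperbenzoic acid, OOC(=O)c1cccc(Cl)c1
Why: Rubottom oxidation: the electron-rich tetrasubstituted silyl enol ether is epoxidised far faster than the terminal alkene and on the α face, opposite the syn-axial C10 methyl, so silyl migration and desilylation give the 8α-hydroxy (8β-methyl) ketone.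

Step 7
Reactants: 12 8α-hydroxy-14,15,16-trinorlabd-12-en-7-one
Product: 13 6ξ,8α-dihydroxy-14,15,16-trinorlabd-12-en-7-one
Conditions: KN(SiMe3)2 (2.2 equiv), THF, −78 °C; 2-(phenylsulfonyl)-3-phenyloxaziridine; then AcOH
Reagents that add atoms: 2-(phenylsulfonyl)-3-phenyloxaziridine, O=S(=O)(N1OC1c1ccccc1)c1ccccc1
Why: Enolate hydroxylation with an N-sulfonyloxaziridine: C6 is the only enolisable position of the alkoxide ketone, and the configuration of the new C6 carbinol (α expected) is irrelevant because it is oxidised in step 8.

Step 8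
Reactants: 13 6ξ,8α-dihydroxy-14,15,16-trinorlabd-12-en-7-one
Product: 14 8α-hydroxy-14,15,16-trinorlabd-12-ene-6,7-dione
Conditions: Dess–Martin periodinane, NaHCO3, CH2Cl2, 0 °C; crude product used at once
Reagents that add atoms: none
Why: Periodinane oxidation of the secondary α-ketol to the 1,2-diketone under buffered, non-enolising conditions should leave the tertiary 8-OH and the C5 centre untouched.

Step 9
Reactants: 14 8α-hydroxy-14,15,16-trinorlabd-12-ene-6,7-dione
Product: 15 14,15,16-trinorlabd-12-ene-6β,7β,8α-triol
Conditions: NaBH4, CeCl3·7H2O, MeOH/THF, −78 → −20 °C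
Reagents that add atoms: none
Why: Borohydride reduction should deliver hydride to both carbonyls from the α face: at C6 the β face is blocked by the syn-axial C4β and C10 methyls (axial 6β-OH), and at C7 axial α attack anti to the C8β methyl gives the equatorial 7β-OH, so the cis-6β,7β-diol next to the 8α-OH should result.

Step 10
Reactants: 15 14,15,16-trinorlabd-12-ene-6β,7β,8α-triol; 16 methacrolein
Product: 17 (12E)-6β,7β,8α-trihydroxy-15-norlabd-12-en-14-al
Conditions: RuCl2(SIMes)(=CH-C6H4-2-OiPr) (second-generation Hoveyda–Grubbs catalyst, 5 mol %), 16 (excess), CH2Cl2, 40 °C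
Reagents that add atoms: 16 methacrolein, C=C(C)C=O
Why: Olefin cross-metathesis of the monosubstituted alkene with the 1,1-disubstituted enal, driven by loss of ethene, should give the conjugated trisubstituted enal as the thermodynamically preferred E isomer at C12=C13, and free hydroxyls are tolerated.

Step 11
Reactants: 17 (12E)-6β,7β,8α-trihydroxy-15-norlabd-12-en-14-al
Product: 18 (12E)-labda-12,14-diene-6β,7β,8α-triol
Conditions: Ph3PCH3Br, KOtBu, THF, 0 °C; then 17, −78 → 0 °C (excess ylide)
Reagents that add atoms: methyltriphenylphosphonium bromide, C[P+](c1ccccc1)(c1ccccc1)c1ccccc1.[Br-]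
Why: Wittig methylenation of the aldehyde completes the 12E,14-diene without touching the C12=C13 geometry, and excess ylide compensates for the three hydroxyls.

Step 12
Reactants: 18 (12E)-labda-12,14-diene-6β,7β,8α-triol
Product: 19 (12E)-7β-acetoxylabda-12,14-diene-6β,8α-diol (target)
Conditions: Ac2O, pyridine, 0 °C → rt
Reagents that add atoms: acetic anhydride, CC(=O)OC(C)=O
Why: Kinetic acylation should pick the equatorial secondary 7β-OH, because the axial 6β-OH is 1,3-diaxial to the C4β and C10 methyls and the 8α-OH is tertiary.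

**Compound list**

1 | (R)-(−)-carvone, (5R)-2-methyl-5-(prop-1-en-2-yl)cyclohex-2-en-1-one | O=C1C(C)=CC[C@@H](C(C)=C)C1 | starting material
2 | 6-methylcarvone, (5R)-2,6-dimethyl-5-(prop-1-en-2-yl)cyclohex-2-en-1-one (C6 epimer mixture) | O=C1C(C)=CC[C@@H](C(C)=C)C1C | intermediate
3 | 2,3-bis(phenylsulfonyl)prop-1-ene | C=C(CS(=O)(=O)c1ccccc1)S(=O)(=O)c1ccccc1 | starting material
4 | allylated ketone, (5S,6S)-2,6-dimethyl-6-[2-(phenylsulfonyl)prop-2-en-1-yl]-5-(prop-1-en-2-yl)cyclohex-2-en-1-one (sulfonylallyl group trans to isopropenyl) | O=C1C(C)=CC[C@@H](C(C)=C)[C@]1(C)CC(=C)S(=O)(=O)c2ccccc2 | intermediate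
5 | 2ξ-(phenylsulfonyl)-11,12,13,14,15,16-hexanorlabd-7-en-9-one, (4aS,8aS)-2,5,5,8a-tetramethyl-7-(phenylsulfonyl)-4a,5,6,7,8,8a-hexahydronaphthalen-1(4H)-one (trans-fused, C2 epimers) | O=C1C(C)=CC[C@H]2C(C)(C)CC(S(=O)(=O)c3ccccc3)C[C@@]21C | intermediate
6 | allylmagnesium bromide | C=CC[Mg]Br | starting material
7 | 2ξ-(phenylsulfonyl)-14,15,16-trinorlabda-7,12-dien-9-ol (allyl α, 9β-OH expected; C2 epimers) | C=CC[C@]1(O)C(C)=CC[C@H]2C(C)(C)CC(S(=O)(=O)c3ccccc3)C[C@@]21C | intermediate
8 | 2ξ-(phenylsulfonyl)-14,15,16-trinorlabda-8,12-dien-7-one (C2 epimers) | C=CCC1=C(C)C(=O)C[C@H]2C(C)(C)CC(S(=O)(=O)c3ccccc3)C[C@@]21C | intermediate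
9 | lithium enolate, lithium 14,15,16-trinorlabda-7,12-dien-7-olate (9α-H) | C=CC[C@H]1C(C)=C(O[Li])C[C@H]2C(C)(C)CCC[C@@]21C | intermediate
10 | 7-(trimethylsilyloxy)-14,15,16-trinorlabda-7,12-diene (9α-H, allyl β) | C=CC[C@H]1C(C)=C(O[Si](C)(C)C)C[C@H]2C(C)(C)CCC[C@@]21C | intermediate
11 | silyloxy ketone, 8α-(trimethylsilyloxy)-14,15,16-trinorlabd-12-en-7-one (C17 methyl β) | C=CC[C@H]1[C@](C)(O[Si](C)(C)C)C(=O)C[C@H]2C(C)(C)CCC[C@@]21C | intermediate
12 | 8α-hydroxy-14,15,16-trinorlabd-12-en-7-one (C17 methyl β) | C=CC[C@H]1[C@](C)(O)C(=O)C[C@H]2C(C)(C)CCC[C@@]21C | intermediate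
13 | 6ξ,8α-dihydroxy-14,15,16-trinorlabd-12-en-7-one (6α-OH expected) | C=CC[C@H]1[C@](C)(O)C(=O)C(O)[C@H]2C(C)(C)CCC[C@@]21C | intermediate
14 | 8α-hydroxy-14,15,16-trinorlabd-12-ene-6,7-dione | C=CC[C@H]1[C@](C)(O)C(=O)C(=O)[C@H]2C(C)(C)CCC[C@@]21C | intermediate
15 | 14,15,16-trinorlabd-12-ene-6β,7β,8α-triol | C=CC[C@H]1[C@](C)(O)[C@@H](O)[C@@H](O)[C@H]2C(C)(C)CCC[C@@]21C | intermediate
16 | methacrolein, 2-methylprop-2-enal | C=C(C)C=O | starting material
17 | (12E)-6β,7β,8α-trihydroxy-15-norlabd-12-en-14-al | O=C/C(C)=C/C[C@H]1[C@](C)(O)[C@@H](O)[C@@H](O)[C@H]2C(C)(C)CCC[C@@]21C | intermediate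
18 | (12E)-labda-12,14-diene-6β,7β,8α-triol | C=C/C(C)=C/C[C@H]1[C@](C)(O)[C@@H](O)[C@@H](O)[C@H]2C(C)(C)CCC[C@@]21C | intermediate
19 | (12E)-7β-acetoxylabda-12,14-diene-6β,8α-diol (CNP0225877.1) | C=C/C(C)=C/C[C@H]1[C@](C)(O)[C@@H](OC(C)=O)[C@@H](O)[C@H]2C(C)(C)CCC[C@@]21C | target

**Step count and risks**

Total steps: 12. Longest linear sequence: 12 steps (from 1).

Steps most likely to fail:

Step 2. In the one-flask relay the iron-hydride stage may be disturbed by the lithium sulfinate and amine left from the enolate stage. Hydrogen-atom transfer may also simply hydrogenate the isopropenyl group, or reduce the vinyl sulfone or the enone, before the radical closes the ring. Fallback: the sequence is stopped after the ionic stage and allylated ketone 4 is isolated. Dry HCl in Et2O at 0 °C adds in the Markovnikov sense to the isopropenyl group to give the tertiary chloride F1. Bu3SnH with AIBN (slow addition, benzene, 80 °C) then generates the same tertiary C4 radical by chlorine abstraction, and its 6-endo addition to the vinyl sulfone returns to 5.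

Step 9. The 1,2-dione may enolise toward C5 (diosphenol formation with loss of the C5 configuration) before or during reduction, and hydride delivery may not be fully α-selective at both carbonyls. Fallback, avoiding the dione, sets out from hydroxy ketone 12:
- KN(SiMe3)2 and PhNTf2 give the enol triflate F2, and Pd(OAc)2, PPh3, Bu3N and HCO2H reduce it to the Δ6-alkene F3.
- mCPBA, directed by the allylic 8α-OH and by the open α face, gives the 6α,7α-epoxide F4.
- Aqueous HClO4 in THF opens it trans-diaxially with water at C6 to the 6β,7α,8α-triol F5.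
- Bu2SnO, then NBS, oxidises the secondary hydroxyl of the cis-7,8-diol through its stannylene acetal to the 6β,8α-dihydroxy 7-ketone F6.
- NaBH4 delivers hydride to C7 from the α face, which returns to triol 15.

Step 5. Three events are asked of one dissolving-metal step. The C2–S bond may be cleaved incompletely or on the aryl side, the terminal alkene may be partly reduced, and the enolate may protonate or equilibrate before silylation. Fallback: the sulfone is removed earlier and separately. From alcohol 7, sodium amalgam (Na(Hg), Na2HPO4, MeOH) cleaves the C2–S bond to give the sulfone-free alcohol F7. Pyridinium chlorochromate converts it by the same oxidative transposition into the sulfone-free enone F8. A plain Li/NH3 reduction with Me3SiCl trapping, now with one task only, returns to silyl enol ether 10.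

**Further compounds**

F1 | step 2 | tertiary chloride, (5R,6S)-5-(2-chloropropan-2-yl)-2,6-dimethyl-6-[2-(phenylsulfonyl)prop-2-en-1-yl]cyclohex-2-en-1-one | O=C1C(C)=CC[C@@H](C(C)(C)Cl)[C@]1(C)CC(=C)S(=O)(=O)c2ccccc2
F2 | step 9 | enol triflate, 8α-hydroxy-14,15,16-trinorlabda-6,12-dien-7-yl trifluoromethanesulfonate | C=CC[C@H]1[C@](C)(O)C(OS(=O)(=O)C(F)(F)F)=C[C@H]2C(C)(C)CCC[C@@]21C
F3 | step 9 | Δ6-alkene, 14,15,16-trinorlabda-6,12-dien-8α-ol | C=CC[C@H]1[C@](C)(O)C=C[C@H]2C(C)(C)CCC[C@@]21C
F4 | step 9 | 6α,7α-epoxide, 6α,7α-epoxy-14,15,16-trinorlabd-12-en-8α-ol | C=CC[C@H]1[C@](C)(O)[C@@H]3O[C@@H]3[C@H]2C(C)(C)CCC[C@@]21C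
F5 | step 9 | 14,15,16-trinorlabd-12-ene-6β,7α,8α-triol | C=CC[C@H]1[C@](C)(O)[C@H](O)[C@@H](O)[C@H]2C(C)(C)CCC[C@@]21C
F6 | step 9 | 6β,8α-dihydroxy-14,15,16-trinorlabd-12-en-7-one | C=CC[C@H]1[C@](C)(O)C(=O)[C@@H](O)[C@H]2C(C)(C)CCC[C@@]21C
F7 | step 5 | sulfone-free alcohol, 14,15,16-trinorlabda-7,12-dien-9-ol (allyl α, 9β-OH expected) | C=CC[C@]1(O)C(C)=CC[C@H]2C(C)(C)CCC[C@@]21C
F8 | step 5 | sulfone-free enone, 14,15,16-trinorlabda-8,12-dien-7-one | C=CCC1=C(C)C(=O)C[C@H]2C(C)(C)CCC[C@@]21C
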